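We decide to take the dissolved gas as standing at its saturation 41 mM and to reckon just the shortfall, a small correction to a large number.

| flask | substrate | gas phase | remark | time |
|---|---|---|---|---|
| gamma | 0.050 M | 41 mM (held) | run made earlier |  |
| eta | 0.20 M | 41 mM (held) | run made earlier |  |
| flask | 0.10 M | 41 mM (held) |  | 12 min |

| run | time / min | product / % |
|---|---|---|
| gamma | 1.00 | 1 |
| gamma | 1.50 | 5 |
| gamma | 2.50 | 9 |
| gamma | 4.00 | 19 |
| gamma | 8.00 | 35 |
| gamma | 12.0 | 51 |
| eta | 2.00 | 4 |
| eta | 4.00 | 16 |
| eta | 6.00 | 21 |
| eta | 8.00 | 32 |
| eta | 10.0 | 39 |
| eta | 12.0 | 46 |

(standard deviation of a reading: 2 percentage points)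

- at the start none of the gas is dissolved
- what was read earlier has a scatter of 2 percentage points, one standard deviation
- on the list of suspects stand: gas phase <-> dissolved gas; substrate + dissolved gas <-> product

1. the product standing at 12 min, as a percentage of the substrate charged
2. concentration of dissolved gas in solution at 12 min, in percent of saturation

From 4.00 min to 12.0 min, the logarithm of the substrate left falls at 0.0628 min⁻¹ in gamma and 0.0552 min⁻¹ in eta. The flask's charge lies between theirs, so we take the mean, k′ = 0.0590 min⁻¹, a pseudo-first-order constant. Drawn back to zero product, these lines give a lag τ = 0.745 min, a reading that carries the scatter, and we take it as the time the liquid needs to fill with gas.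

That is the first rung of the ladder. The second is the substrate's half-life, 11.7 min, far longer than τ. So in the flask at 12 min we reckon 48.5% product.

The third rung is the balance of the gas: supply, the shortfall over τ, matches use, k′ times the substrate. The share of saturation missing is then g times the substrate left, where g = k′τ/csat = 1.07 M⁻¹ is the deficit constant. With 0.0515 M left, 5.52% is missing, so we say 94.5%.

The forecast, calling the reaction “roughly first order in substrate”, gives 49% and 93%, and ours puts the gas higher.

The flask gives 48.7% and 94.3%.

    gas phase ⇌ dissolved gas, rate k1*(csat - [dissolved gas]) (kL = 1.35 min⁻¹)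
    substrate + dissolved gas ⇌ product (K = 480 M⁻¹, k = 1.60 M⁻¹ min⁻¹)

The flask's gas is short by 5.70%, and g with the 51% of substrate left gives 5.50%. Left ten times as long, the flask reaches 95.1% product against its 48.7%, so the time allowed is the main reason that about half of the substrate is still there at 12 min. In the neighbour flask read at 3.0 min, with 87% of the substrate left, g gives 9.34% missing, and that neighbour's 0.0366 M of dissolved gas is short by 10.6%.

(The earlier runs and the new flask were computed from invented constants; scatter was added.)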